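**Assumption:** natural (R)-(−)-linalyl acetate of high enantiomeric purity is taken as the purchasable chiral starting material (if only (R)-(−)-linalool is in stock, one acetylation with Ac2O/DMAP precedes step 1).

## Retrosynthetic overview

1. Diene side chain: cut C2'–C3' (Heck) into 2-vinylchromanol 13 and E-vinyl iodide 18, the latter from dihydro-β-ionone by alkyne formation and carboalumination.
2. Dihydropyran ring: O1–C8a bond by oxidative para C–O closure of the m-(3-hydroxyalkyl)phenol 11; the carbinol C–O bond of the pool fragment is never broken.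
3. Benzene ring (key ring): Diels–Alder cycloaddition of Danishefsky's diene 7 with nitroalkene 6, aromatized by loss of MeOH and HNO2.
4. Nitroalkene 6 from (R)-linalyl acetate 1 by selective ozonolysis and Henry condensation; C3 of 1 becomes C2 of the target.
5. Ring order: trimethylcyclohexene ring bought, benzene ring by cycloaddition, dihydropyran ring by C–O closure, side chain attached last.

## Route

Step 1
Reactants: 1 (3R)-3,7-dimethylocta-1,6-dien-3-yl acetate [(R)-linalyl acetate]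
Product: 3 (3R)-3-methyl-6-oxohex-1-en-3-yl acetate, via secondary ozonide 2 (not isolated)
Conditions: O3 (1.0 equiv), CH2Cl2, −78 °C; then PPh3, −78 °C → rt
Reagents that add atoms: ozone ([O-][O+]=O)
Why: Ozone adds by 1,3-dipolar cycloaddition (Criegee ozonolysis) much faster to the electron-rich trisubstituted alkene than to the vinyl group deactivated by the allylic acetate, and PPh3 reduces the ozonide to the aldehyde without touching the stereocenter.

Step 2
Reactants: 3 (3R)-3-methyl-6-oxohex-1-en-3-yl acetate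
Product: 6 (3R,6E)-3-methyl-7-nitrohepta-1,6-dien-3-yl acetate, via nitro alcohol 4 (not isolated), via mesylate 5 (not isolated)
Conditions: MeNO2 (5 equiv), KOtBu (10 mol %), THF/t-BuOH, 0 °C; then MsCl, Et3N, CH2Cl2, −10 °C
Reagents that add atoms: nitromethane (C[N+](=O)[O-])
Why: Henry (nitroaldol) addition followed by mesylation and E1cB elimination gives the conjugated E-nitroalkene, a strongly activated dienophile, while the tertiary acetate keeps the carbinol oxygen from adding to it in an oxa-Michael reaction.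

Step 3
Reactants: 6 (3R,6E)-3-methyl-7-nitrohepta-1,6-dien-3-yl acetate; 7 (E)-1-methoxy-3-(trimethylsilyloxy)buta-1,3-diene (Danishefsky's diene)
Product: 11 3-[(3R)-3-hydroxy-3-methylpent-4-en-1-yl]phenol, via cycloadduct 8 (not isolated), via aryl silyl ether 9 (not isolated), via phenol acetate 10 (not isolated)
Conditions: 7 (2 equiv), PhMe, 85 °C; then DBU, 60 °C; then KOH, MeOH–H2O, 50 °C
Reagents that add atoms: none
Why: The thermal Diels–Alder cycloaddition joins C4 of the siloxydiene to the β-carbon and C1 to the nitro-bearing carbon of the nitroalkene (nitroalkene as alkyne equivalent), DBU then expels methanol (E1cB) and nitrous acid to aromatize the new ring, and hydroxide removes the silyl and acetyl groups; the ring stereocenters of 8 are erased and the carbinol center is a spectator.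

Step 4
Reactants: 11 3-[(3R)-3-hydroxy-3-methylpent-4-en-1-yl]phenol
Product: 13 (2R)-2-ethenyl-2-methyl-3,4-dihydro-2H-chromen-6-ol, via acetoxy dienone 12 (not isolated)
Conditions: PhI(OAc)2 (2.2 equiv), MeCN, −10 °C; then Zn, AcOH, 0 °C → rt
Reagents that add atoms: none
Why: In this hypervalent-iodine oxidative phenol cyclisation the phenoxenium-type species is captured at the para carbon by the tethered tertiary hydroxyl through a six-membered transition state, the more easily oxidised chromanol is carried on to acetoxy dienone 12 and zinc reduces it back, so the carbinol C–O bond is never broken and C2 keeps the R configuration.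

Step 5
Reactants: 14 4-(2,6,6-trimethylcyclohex-1-en-1-yl)butan-2-one (dihydro-β-ionone)
Product: 16 2-(but-3-yn-1-yl)-1,3,3-trimethylcyclohex-1-ene, via enol phosphate 15 (not isolated)
Conditions: LiN(iPr)2 (1.1 equiv), THF, −78 °C; ClP(O)(OEt)2; then LiN(iPr)2 (2.3 equiv), −78 °C → rt
Reagents that add atoms: none
Why: Kinetic deprotonation at the methyl group, O-phosphorylation and double elimination of the enol phosphate (Negishi methyl ketone to alkyne conversion) give the terminal alkyne without disturbing the tetrasubstituted ring alkene.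

Step 6
Reactants: 16 2-(but-3-yn-1-yl)-1,3,3-trimethylcyclohex-1-ene
Product: 18 2-[(3E)-4-iodo-3-methylbut-3-en-1-yl]-1,3,3-trimethylcyclohex-1-ene, via alkenylalane 17 (not isolated)
Conditions: Me3Al (2 equiv), Cp2ZrCl2 (20 mol %), CH2Cl2, rt; then I2, THF, −30 °C
Reagents that add atoms: trimethylaluminium (C[Al](C)C); iodine (II)
Why: Cp2ZrCl2-catalysed syn-carboalumination (Negishi) places methyl on the internal and aluminium on the terminal alkyne carbon, and iodinolysis with retention gives the E-vinyl iodide.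

Step 7
Reactants: 13 (2R)-2-ethenyl-2-methyl-3,4-dihydro-2H-chromen-6-ol; 18 2-[(3E)-4-iodo-3-methylbut-3-en-1-yl]-1,3,3-trimethylcyclohex-1-ene
Product: 19 (2R)-2-methyl-2-[(1E,3E)-4-methyl-6-(2,6,6-trimethylcyclohex-1-en-1-yl)hexa-1,3-dien-1-yl]-3,4-dihydro-2H-chromen-6-ol
Conditions: Pd(OAc)2 (5 mol %), Bu4NCl, NaHCO3, DMF (degassed), 45 °C
Reagents that add atoms: none
Why: In this Mizoroki–Heck coupling under ligand-free Jeffery conditions the alkenylpalladium adds to the terminal carbon of the vinyl group and β-hydride elimination, possible only away from the quaternary C2, gives the E,E-diene with retention of the vinyl iodide geometry and of the stereocenter.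

## Compound list

1 | (3R)-3,7-dimethylocta-1,6-dien-3-yl acetate [(R)-linalyl acetate] | C=C[C@](C)(OC(C)=O)CCC=C(C)C | starting material
2 | (3R)-5-(5,5-dimethyl-1,2,4-trioxolan-3-yl)-3-methylpent-1-en-3-yl acetate (secondary ozonide, mixture at the ring carbon) | C=C[C@](C)(OC(C)=O)CCC1OOC(C)(C)O1 | intermediate
3 | (3R)-3-methyl-6-oxohex-1-en-3-yl acetate | C=C[C@](C)(OC(C)=O)CCC=O | intermediate
4 | (3R)-6-hydroxy-3-methyl-7-nitrohept-1-en-3-yl acetate (mixture at C6) | C=C[C@](C)(OC(C)=O)CCC(O)C[N+](=O)[O-] | intermediate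
5 | (3R)-3-methyl-6-(methylsulfonyloxy)-7-nitrohept-1-en-3-yl acetate (mixture at C6) | C=C[C@](C)(OC(C)=O)CCC(OS(C)(=O)=O)C[N+](=O)[O-] | intermediate
6 | (3R,6E)-3-methyl-7-nitrohepta-1,6-dien-3-yl acetate | C=C[C@](C)(OC(C)=O)CC/C=C/[N+](=O)[O-] | intermediate
7 | (E)-1-methoxy-3-(trimethylsilyloxy)buta-1,3-diene (Danishefsky's diene) | CO/C=C/C(=C)O[Si](C)(C)C | starting material
8 | (3R)-5-[5-methoxy-6-nitro-3-(trimethylsilyloxy)cyclohex-3-en-1-yl]-3-methylpent-1-en-3-yl acetate (mixture of ring diastereomers) | C=C[C@](C)(OC(C)=O)CCC1CC(O[Si](C)(C)C)=CC(OC)C1[N+](=O)[O-] | intermediate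
9 | (3R)-3-methyl-5-[3-(trimethylsilyloxy)phenyl]pent-1-en-3-yl acetate | C=C[C@](C)(OC(C)=O)CCc1cccc(O[Si](C)(C)C)c1 | intermediate
10 | (3R)-5-(3-hydroxyphenyl)-3-methylpent-1-en-3-yl acetate | C=C[C@](C)(OC(C)=O)CCc1cccc(O)c1 | intermediate
11 | 3-[(3R)-3-hydroxy-3-methylpent-4-en-1-yl]phenol | C=C[C@](C)(O)CCc1cccc(O)c1 | intermediate
12 | (2R)-2-ethenyl-2-methyl-6-oxo-3,4,6,8a-tetrahydro-2H-chromen-8a-yl acetate (mixture at C8a) | C=C[C@@]1(C)CCC2=CC(=O)C=CC2(OC(C)=O)O1 | intermediate
13 | (2R)-2-ethenyl-2-methyl-3,4-dihydro-2H-chromen-6-ol | C=C[C@@]1(C)CCc2cc(O)ccc2O1 | intermediate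
14 | 4-(2,6,6-trimethylcyclohex-1-en-1-yl)butan-2-one (dihydro-β-ionone) | CC(=O)CCC1=C(C)CCCC1(C)C | starting material
15 | diethyl 4-(2,6,6-trimethylcyclohex-1-en-1-yl)but-1-en-2-yl phosphate | C=C(CCC1=C(C)CCCC1(C)C)OP(=O)(OCC)OCC | intermediate
16 | 2-(but-3-yn-1-yl)-1,3,3-trimethylcyclohex-1-ene | C#CCCC1=C(C)CCCC1(C)C | intermediate
17 | dimethyl[(1E)-2-methyl-4-(2,6,6-trimethylcyclohex-1-en-1-yl)but-1-en-1-yl]aluminium | C[Al](C)/C=C(\C)CCC1=C(C)CCCC1(C)C | intermediate
18 | 2-[(3E)-4-iodo-3-methylbut-3-en-1-yl]-1,3,3-trimethylcyclohex-1-ene | I/C=C(\C)CCC1=C(C)CCCC1(C)C | intermediate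
19 | (2R)-2-methyl-2-[(1E,3E)-4-methyl-6-(2,6,6-trimethylcyclohex-1-en-1-yl)hexa-1,3-dien-1-yl]-3,4-dihydro-2H-chromen-6-ol | CC1=C(CC/C(C)=C/C=C/[C@@]2(C)CCc3cc(O)ccc3O2)C(C)(C)CCC1 | target

## Step count and risks

Total step count: 7. Longest linear sequence: 5 steps (steps 1, 2, 3, 4 and 7); steps 5 and 6 make the vinyl iodide that enters in step 7.

**Step 3 (cycloaddition and aromatization).** The alkyl nitroalkene may give open-chain Michael-type adducts with the silyl enol ether, or the sequence may stall at a nitro diene or 4-nitrocyclohexenone before HNO2 is lost. The fallback buys the arene and makes the aryl–alkyl bond by cross-coupling after a one-carbon radical excision; it sets out from 1 and comes back at 11. Compound 1 is saponified (KOH, MeOH) to (3R)-3,7-dimethylocta-1,6-dien-3-ol F1. Ozonolysis (O3; PPh3) gives the lactol (5R)-5-ethenyl-5-methyloxolan-2-ol F2. Alkoxy-radical β-fragmentation (PhI(OAc)2, I2, visible light, Suárez conditions) gives (3R)-5-iodo-3-methylpent-1-en-3-yl formate F3. Zinc insertion (Zn, LiCl, THF) gives [(3R)-3-(formyloxy)-3-methylpent-4-en-1-yl](iodo)zinc F4. Negishi coupling with commercial tert-butyl(3-iodophenoxy)dimethylsilane (Pd(OAc)2, SPhos, THF) gives (3R)-5-[3-(tert-butyldimethylsilyloxy)phenyl]-3-methylpent-1-en-3-yl formate F5. K2CO3 in MeOH removes the formyl and silyl groups and returns 11.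

**Step 4 (oxidative C–O closure).** Closure may occur partly at the ortho carbon, the over-oxidised dienone may open to the side-chain quinone before it is reduced, and the tertiary allylic alcohol may ionise. The fallback replaces the oxidative closure by halogenation and a palladium-catalysed etherification; it sets out from 11 and comes back at 13. Para-selective bromination (Bu4NBr3, CH2Cl2/MeOH, 0 °C) gives 4-bromo-3-[(3R)-3-hydroxy-3-methylpent-4-en-1-yl]phenol F6. Silylation of the phenol (t-BuMe2SiCl, imidazole) gives (3R)-5-[2-bromo-5-(tert-butyldimethylsilyloxy)phenyl]-3-methylpent-1-en-3-ol F7. Intramolecular Buchwald C–O coupling of the tertiary alcohol (Pd(OAc)2, 2-(di-tert-butylphosphino)-1,1'-binaphthyl, Cs2CO3, PhMe, 80 °C) gives tert-butyl{[(2R)-2-ethenyl-2-methyl-3,4-dihydro-2H-chromen-6-yl]oxy}dimethylsilane F8. Bu4NF returns 13.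

**Step 7 (Heck coupling).** The alkene sits next to a quaternary carbon, and zerovalent palladium could ionise the tertiary allylic aryl ether of 13 or of the product, giving ring opening or racemisation. The fallback is a palladium-free Julia–Kocienski olefination; it sets out from 13 and from alane 17 and comes back at 19. Compound 13 is silylated (i-Pr3SiCl, imidazole) to {[(2R)-2-ethenyl-2-methyl-3,4-dihydro-2H-chromen-6-yl]oxy}tri(propan-2-yl)silane F9. Oxidative cleavage of the vinyl group (OsO4 cat., NaIO4, 2,6-lutidine, dioxane/H2O) gives (2R)-2-methyl-6-{[tri(propan-2-yl)silyl]oxy}-3,4-dihydro-2H-chromene-2-carbaldehyde F10. Alane 17 (made as in step 6, before the iodine quench) is trapped with paraformaldehyde to give (2E)-3-methyl-5-(2,6,6-trimethylcyclohex-1-en-1-yl)pent-2-en-1-ol F11. Mitsunobu reaction with 1-phenyl-1H-tetrazole-5-thiol (PPh3, diisopropyl azodicarboxylate) gives 5-{[(2E)-3-methyl-5-(2,6,6-trimethylcyclohex-1-en-1-yl)pent-2-en-1-yl]sulfanyl}-1-phenyl-1H-tetrazole F12. Oxidation (H2O2, (NH4)6Mo7O24, EtOH) gives 5-{[(2E)-3-methyl-5-(2,6,6-trimethylcyclohex-1-en-1-yl)pent-2-en-1-yl]sulfonyl}-1-phenyl-1H-tetrazole F13. Deprotonation (KN(SiMe3)2, DME, −60 °C) and addition of F10 gives the E,E-diene {[(2R)-2-methyl-2-[(1E,3E)-4-methyl-6-(2,6,6-trimethylcyclohex-1-en-1-yl)hexa-1,3-dien-1-yl]-3,4-dihydro-2H-chromen-6-yl]oxy}tri(propan-2-yl)silane F14. Bu4NF returns 19.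

## Further compounds

F1 | step 3 | (3R)-3,7-dimethylocta-1,6-dien-3-ol | C=C[C@](C)(O)CCC=C(C)C
F2 | step 3 | (5R)-5-ethenyl-5-methyloxolan-2-ol | C=C[C@@]1(C)CCC(O)O1
F3 | step 3 | (3R)-5-iodo-3-methylpent-1-en-3-yl formate | C=C[C@](C)(OC=O)CCI
F4 | step 3 | [(3R)-3-(formyloxy)-3-methylpent-4-en-1-yl](iodo)zinc | C=C[C@](C)(OC=O)CC[Zn]I
F5 | step 3 | (3R)-5-[3-(tert-butyldimethylsilyloxy)phenyl]-3-methylpent-1-en-3-yl formate | C=C[C@](C)(OC=O)CCc1cccc(O[Si](C)(C)C(C)(C)C)c1
F6 | step 4 | 4-bromo-3-[(3R)-3-hydroxy-3-methylpent-4-en-1-yl]phenol | C=C[C@](C)(O)CCc1cc(O)ccc1Br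
F7 | step 4 | (3R)-5-[2-bromo-5-(tert-butyldimethylsilyloxy)phenyl]-3-methylpent-1-en-3-ol | C=C[C@](C)(O)CCc1cc(O[Si](C)(C)C(C)(C)C)ccc1Br
F8 | step 4 | tert-butyl{[(2R)-2-ethenyl-2-methyl-3,4-dihydro-2H-chromen-6-yl]oxy}dimethylsilane | C=C[C@@]1(C)CCc2cc(O[Si](C)(C)C(C)(C)C)ccc2O1
F9 | step 7 | {[(2R)-2-ethenyl-2-methyl-3,4-dihydro-2H-chromen-6-yl]oxy}tri(propan-2-yl)silane | C=C[C@@]1(C)CCc2cc(O[Si](C(C)C)(C(C)C)C(C)C)ccc2O1
F10 | step 7 | (2R)-2-methyl-6-{[tri(propan-2-yl)silyl]oxy}-3,4-dihydro-2H-chromene-2-carbaldehyde | O=C[C@@]1(C)CCc2cc(O[Si](C(C)C)(C(C)C)C(C)C)ccc2O1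
F11 | step 7 | (2E)-3-methyl-5-(2,6,6-trimethylcyclohex-1-en-1-yl)pent-2-en-1-ol | CC1=C(CC/C(C)=C/CO)C(C)(C)CCC1
F12 | step 7 | 5-{[(2E)-3-methyl-5-(2,6,6-trimethylcyclohex-1-en-1-yl)pent-2-en-1-yl]sulfanyl}-1-phenyl-1H-tetrazole | CC1=C(CC/C(C)=C/CSc2nnnn2-c2ccccc2)C(C)(C)CCC1
F13 | step 7 | 5-{[(2E)-3-methyl-5-(2,6,6-trimethylcyclohex-1-en-1-yl)pent-2-en-1-yl]sulfonyl}-1-phenyl-1H-tetrazole | CC1=C(CC/C(C)=C/CS(=O)(=O)c2nnnn2-c2ccccc2)C(C)(C)CCC1
F14 | step 7 | {[(2R)-2-methyl-2-[(1E,3E)-4-methyl-6-(2,6,6-trimethylcyclohex-1-en-1-yl)hexa-1,3-dien-1-yl]-3,4-dihydro-2H-chromen-6-yl]oxy}tri(propan-2-yl)silane | CC1=C(CC/C(C)=C/C=C/[C@@]2(C)CCc3cc(O[Si](C(C)C)(C(C)C)C(C)C)ccc3O2)C(C)(C)CCC1
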